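## Retrosynthetic overview

1. The target 17 comes from the macrocyclic enyne 16 by hydration of a C10≡C11 alkyne, so the base-sensitive C10 ketone is unmasked last.
2. The 14-membered ring of 16 closes at C11–C12 by intramolecular Sonogashira coupling of seco compound 14, an (E)-α-bromoacrylate made from the C13 aldehyde of 13.
3. 13 is made by a visible-light acyl-radical conjugate addition that forms C3–C4 and joins the carvone-derived acid 10 to the exo-methylene oxolanone 7.
4. The oxolan-3-one ring of 7 (C7–C8 bond, quaternary C8) comes from a rhodium-carbenoid C–H insertion with retention in diazoketone 5, built from (R)-propylene oxide.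
5. Ring order: oxolanone first, 14-membered carbocycle second. C1 is bought in (R)-carvone, C8 in (R)-propylene oxide, and C5 is set from C8 at the macrocycle stage.

Assumption and numbering: the target is taken exactly as the SMILES gives it, (1R,5S,8R) with C14 cis to CO2Me; carbons are numbered C1 (CH–isopropenyl), C2H2, C3=O, C4H2, C5H–O, C6=O, C7H2, C8(CH3)–O, C9H2, C10=O, C11H2, C12(CO2Me)=C13H, C14H2.

## Route

Step 1
Reactants: 1 (R)-2-methyloxirane
Product: 2 (2R)-pent-4-yn-2-ol
Conditions: LiC≡CH·H2NCH2CH2NH2, DMSO, 0 °C to 23 °C; then H2O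
Reagents that add atoms: lithium acetylide [Li+].[C-]#C
Why: Acetylide opens the epoxide by SN2 at the unsubstituted carbon (epoxide alkynylation), so the carbinol centre, the future C8, is not touched.

Step 2
Reactants: 2 (2R)-pent-4-yn-2-ol
Product: 3 2-{[(2R)-pent-4-yn-2-yl]oxy}acetic acid
Conditions: NaH (2.5 equiv), BrCH2CO2H, THF, 0 °C to 60 °C; then aq. HCl
Reagents that add atoms: bromoacetic acid OC(=O)CBr
Why: Williamson etherification of the sodium alkoxide with sodium bromoacetate installs C5 and C6 without involving the stereocentre.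

Step 3
Reactants: 3 2-{[(2R)-pent-4-yn-2-yl]oxy}acetic acid
Product: 5 1-diazo-3-{[(2R)-pent-4-yn-2-yl]oxy}propan-2-one, via alkoxyacetyl chloride 4 (not isolated)
Conditions: (COCl)2, cat. DMF, CH2Cl2, 0 °C; evaporate; CH2N2 (3 equiv), Et2O, 0 °C
Reagents that add atoms: diazomethane C=[N+]=[N-]
Why: Acylation of diazomethane by the acid chloride (first stage of the Arndt–Eistert sequence) gives the α-alkoxy diazoketone, with excess diazomethane taking up the HCl.

Step 4
Reactants: 5 1-diazo-3-{[(2R)-pent-4-yn-2-yl]oxy}propan-2-one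
Product: 6 (5R)-5-methyl-5-(prop-2-yn-1-yl)oxolan-3-one
Conditions: Rh2(OAc)4 (1 mol%), CH2Cl2, 23 °C, slow addition of 5
Reagents that add atoms: none
Why: Rhodium-carbenoid 1,5 C–H insertion into the oxygen-activated ether methine closes the oxolan-3-one and forms C7–C8 with retention, so the bought carbinol centre becomes quaternary C8 (R).

Step 5
Reactants: 6 (5R)-5-methyl-5-(prop-2-yn-1-yl)oxolan-3-one
Product: 7 (5R)-5-methyl-2-methylidene-5-(prop-2-yn-1-yl)oxolan-3-one
Conditions: (CH2O)n, PhNHMe·CF3CO2H, THF, 65 °C; used at once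
Reagents that add atoms: formaldehyde (as paraformaldehyde) C=O
Why: Mannich-type α-methylenation goes to the unhindered, oxygen-flanked methylene (C5) and not to the neopentyl C7, and installs C4 as an exocyclic CH2.

Step 6
Reactants: 8 (5R)-2-methyl-5-(prop-1-en-2-yl)cyclohex-2-en-1-one ((R)-carvone)
Product: 9 (1R,4R,6R)-1-methyl-4-(prop-1-en-2-yl)-7-oxabicyclo[4.1.0]heptan-2-one
Conditions: 30% H2O2, NaOH (cat.), MeOH, 0 °C
Reagents that add atoms: hydrogen peroxide OO
Why: Weitz–Scheffer nucleophilic epoxidation attacks only the enone, anti to the isopropenyl group, and the two new centres are destroyed in step 7.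

Step 7
Reactants: 9 (1R,4R,6R)-1-methyl-4-(prop-1-en-2-yl)-7-oxabicyclo[4.1.0]heptan-2-one
Product: 10 (3R)-5-oxo-3-(prop-1-en-2-yl)pentanoic acid
Conditions: H5IO6 (2.2 equiv), THF/H2O (3:1), 23 °C
Reagents that add atoms: water O
Why: Periodic acid hydrolyses the epoxy ketone to the ketodiol and cleaves it twice (Malaprade cleavage), excising the methyl-bearing carbon as acetic acid and leaving the acid (future C3) and aldehyde (future C13) arms on the untouched carvone centre (future C1).

Step 8
Reactants: 10 (3R)-5-oxo-3-(prop-1-en-2-yl)pentanoic acid; 7 (5R)-5-methyl-2-methylidene-5-(prop-2-yn-1-yl)oxolan-3-one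
Product: 13 (3R)-6-[(2RS,5R)-5-methyl-3-oxo-5-(prop-2-yn-1-yl)oxolan-2-yl]-5-oxo-3-(prop-1-en-2-yl)hexanal (both C5 epimers), via mixed carbonic anhydride 11 (not isolated), via S-acyl xanthate 12 (not isolated)
Conditions: 10 (1.5 equiv), i-BuOCOCl, N-methylmorpholine, CH2Cl2, −15 °C; then 7 (1.0 equiv, 0.5 M), EtOCS2K (20 mol%), γ-terpinene (1.5 equiv), blue LEDs (460 nm), 25 °C
Reagents that add atoms: none
Why: Proposed new method: a one-pot xanthate-catalysed visible-light acyl-radical Giese addition in which EtOCS2K turns the mixed anhydride into an S-acyl xanthate, 460 nm light homolyses its weak C(acyl)–S bond, the nucleophilic acyl radical adds to the unsubstituted terminus (C4) of the captodative exo-methylene enone, and γ-terpinene returns a hydrogen atom to C5 and an electron to the xanthyl radical (C5 forms as both epimers and is fixed in step 10); the closest known reaction is the nucleophilic-organocatalyst photochemical acyl-radical conjugate addition of acyl chlorides to simple acrylates and enones, not yet shown for an in situ anhydride of an aldehyde-bearing aliphatic acid or for a 2-methylene-oxolan-3-one acceptor.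

Step 9
Reactants: 13 (3R)-6-[(2RS,5R)-5-methyl-3-oxo-5-(prop-2-yn-1-yl)oxolan-2-yl]-5-oxo-3-(prop-1-en-2-yl)hexanal
Product: 14 methyl (2E,5R)-2-bromo-8-[(2RS,5R)-5-methyl-3-oxo-5-(prop-2-yn-1-yl)oxolan-2-yl]-7-oxo-5-(prop-1-en-2-yl)oct-2-enoate
Conditions: (CF3CH2O)2P(O)CH2CO2Me, NaH, THF, 0 °C; Br2, −78 °C; t-BuOK, 18-crown-6, −78 °C; then 13, −78 °C
Reagents that add atoms: methyl bis(2,2,2-trifluoroethyl)phosphonoacetate COC(=O)CP(=O)(OCC(F)(F)F)OCC(F)(F)F; bromine BrBr
Why: The bromophosphonate made in the flask reacts only with the aldehyde in a kinetically controlled Still–Gennari-type Horner–Wadsworth–Emmons olefination, giving the (E)-α-bromoacrylate in which C14 is cis to CO2Me as the target needs.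

Step 10
Reactants: 14 methyl (2E,5R)-2-bromo-8-[(2RS,5R)-5-methyl-3-oxo-5-(prop-2-yn-1-yl)oxolan-2-yl]-7-oxo-5-(prop-1-en-2-yl)oct-2-enoate
Product: 16 methyl (1R,5Z,8R,12S)-1-methyl-10,13-dioxo-8-(prop-1-en-2-yl)-15-oxabicyclo[10.2.1]pentadec-5-en-3-yne-5-carboxylate, via macrocycle C5-epimer mixture 15 (not isolated)
Conditions: Pd(PPh3)4 (10 mol%), CuI (20 mol%), i-Pr2NH (5 equiv), THF, 45 °C, 14 added over 12 h to 1 mM; then DBU (0.3 equiv), 23 °C
Reagents that add atoms: none
Why: Intramolecular Sonogashira coupling closes the 14-membered ring at C11–C12 with retention of the alkene geometry, and DBU then equilibrates C5 (enolisation and retro-oxa-Michael/oxa-Michael through C4) to the expected more stable cis-bridged 5S isomer, in which the rigid enyne bridge spans one face of the oxolane, so C5 is set by C8.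

Step 11
Reactants: 16 methyl (1R,5Z,8R,12S)-1-methyl-10,13-dioxo-8-(prop-1-en-2-yl)-15-oxabicyclo[10.2.1]pentadec-5-en-3-yne-5-carboxylate
Product: 17 methyl (1R,5Z,8R,12S)-1-methyl-3,10,13-trioxo-8-(prop-1-en-2-yl)-15-oxabicyclo[10.2.1]pentadec-5-ene-5-carboxylate (target)
Conditions: Ph3PAuNTf2 (5 mol%), 1,4-dioxane/H2O (10:1), 40 °C
Reagents that add atoms: water O
Why: Gold-catalysed alkyne hydration puts oxygen on C10 because the ester carbonyl (5-endo, 3-alkynoate pattern) and the C6 ketone (6-exo) both deliver to that carbon, and the neutral conditions avoid C5 epimerisation, retro-oxa-Michael opening at C8 and migration of the C12=C13 bond.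

## Compound list

1 | (R)-2-methyloxirane ((R)-propylene oxide) | C[C@@H]1CO1 | starting material
2 | (2R)-pent-4-yn-2-ol | C#CC[C@@H](C)O | intermediate
3 | 2-{[(2R)-pent-4-yn-2-yl]oxy}acetic acid | C#CC[C@@H](C)OCC(=O)O | intermediate
4 | 2-{[(2R)-pent-4-yn-2-yl]oxy}acetyl chloride | C#CC[C@@H](C)OCC(=O)Cl | intermediate
5 | 1-diazo-3-{[(2R)-pent-4-yn-2-yl]oxy}propan-2-one | C#CC[C@@H](C)OCC(=O)C=[N+]=[N-] | intermediate
6 | (5R)-5-methyl-5-(prop-2-yn-1-yl)oxolan-3-one | C#CC[C@]1(C)CC(=O)CO1 | intermediate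
7 | (5R)-5-methyl-2-methylidene-5-(prop-2-yn-1-yl)oxolan-3-one | C#CC[C@]1(C)CC(=O)C(=C)O1 | intermediate
8 | (5R)-2-methyl-5-(prop-1-en-2-yl)cyclohex-2-en-1-one ((R)-carvone) | CC1=CC[C@H](CC1=O)C(C)=C | starting material
9 | (1R,4R,6R)-1-methyl-4-(prop-1-en-2-yl)-7-oxabicyclo[4.1.0]heptan-2-one | C[C@@]12O[C@@H]1C[C@H](CC2=O)C(C)=C | intermediate
10 | (3R)-5-oxo-3-(prop-1-en-2-yl)pentanoic acid | O=CC[C@H](CC(=O)O)C(C)=C | intermediate
11 | 2-methylpropyl carbonic (3R)-5-oxo-3-(prop-1-en-2-yl)pentanoic anhydride | O=CC[C@H](CC(=O)OC(=O)OCC(C)C)C(C)=C | intermediate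
12 | O-ethyl S-[(3R)-5-oxo-3-(prop-1-en-2-yl)pentanoyl] carbonodithioate | O=CC[C@H](CC(=O)SC(=S)OCC)C(C)=C | intermediate
13 | (3R)-6-[(2RS,5R)-5-methyl-3-oxo-5-(prop-2-yn-1-yl)oxolan-2-yl]-5-oxo-3-(prop-1-en-2-yl)hexanal, both epimers at oxolane C2 (= C5) | C=C(C)[C@H](CC=O)CC(=O)CC1O[C@](C)(CC#C)CC1=O | intermediate
14 | methyl (2E,5R)-2-bromo-8-[(2RS,5R)-5-methyl-3-oxo-5-(prop-2-yn-1-yl)oxolan-2-yl]-7-oxo-5-(prop-1-en-2-yl)oct-2-enoate, both epimers at oxolane C2 (= C5) | C=C(C)[C@H](C/C=C(\C(=O)OC)Br)CC(=O)CC1O[C@](C)(CC#C)CC1=O | intermediate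
15 | methyl (1R,5Z,8R,12RS)-1-methyl-10,13-dioxo-8-(prop-1-en-2-yl)-15-oxabicyclo[10.2.1]pentadec-5-en-3-yne-5-carboxylate, both epimers at C12 (= C5) | C=C(C)[C@@H]1C/C=C(\C(=O)OC)C#CC[C@]2(C)CC(=O)C(CC(=O)C1)O2 | intermediate
16 | methyl (1R,5Z,8R,12S)-1-methyl-10,13-dioxo-8-(prop-1-en-2-yl)-15-oxabicyclo[10.2.1]pentadec-5-en-3-yne-5-carboxylate | C=C(C)[C@@H]1C/C=C(\C(=O)OC)C#CC[C@]2(C)CC(=O)[C@H](CC(=O)C1)O2 | intermediate
17 | methyl (1R,5Z,8R,12S)-1-methyl-3,10,13-trioxo-8-(prop-1-en-2-yl)-15-oxabicyclo[10.2.1]pentadec-5-ene-5-carboxylate (CNP0163183.1) | C=C(C)[C@@H]1C/C=C(\C(=O)OC)CC(=O)C[C@]2(C)CC(=O)[C@H](CC(=O)C1)O2 | target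

## Step count and risks

Total steps: 11. Longest linear sequence: 9 (steps 1, 2, 3, 4, 5, 8, 9, 10, 11).

The three steps most likely to fail:

**Step 5 (methylenation to 7).** The product is a captodative α-alkoxy vinyl ketone that can oligomerise, and some reaction at C7 cannot be excluded. The fallback sets out from 6 and replaces the one-pot methylenation by a regiodefined Mannich sequence through storable intermediates. TMSOTf/Et3N gives trimethyl{[(5R)-5-methyl-5-(prop-2-yn-1-yl)-4,5-dihydrofuran-3-yl]oxy}silane F1. Dimethylmethylideneammonium iodide in CH2Cl2 converts this into the Mannich base (2RS,5R)-2-[(dimethylamino)methyl]-5-methyl-5-(prop-2-yn-1-yl)oxolan-3-one F2. MeI gives the methiodide N,N,N-trimethyl-1-[(2RS,5R)-5-methyl-3-oxo-5-(prop-2-yn-1-yl)oxolan-2-yl]methanaminium iodide F3, and NaHCO3 in CH2Cl2/H2O releases 7 minutes before it is needed. The fallback comes back to the route at 7.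

**Step 8 (the proposed new photochemical union).** Four things can go wrong:
- activation of an aldehyde-bearing acid may be diverted through its cyclic pseudo-acid form;
- hydrogen transfer to the stabilised C5 radical may be slow, giving a xanthate-transfer adduct instead;
- enone 7 may polymerise;
- a 1,5-hydrogen shift from the aldehyde to the acyl radical would exchange the two arms and erode C1, although it is estimated to be at least a hundred times slower than addition at 0.5 M acceptor.

The fallback uses known tin-mediated acyl selenide chemistry and sets out from 10 (with 7). (PhSe)2/PBu3 in CH2Cl2 gives Se-phenyl (3R)-5-oxo-3-(prop-1-en-2-yl)pentaneselenoate F4, which is isolated. Slow addition of Bu3SnH with AIBN in benzene at 80 °C in the presence of 7 then gives the thermal acyl-radical conjugate addition. The fallback comes back at 13.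

**Step 10 (macrocyclisation and C5 equilibration).** Alkyne homocoupling, oligomerisation, or slow closure of the 5R seco epimer can lower the yield. The cis preference of the bridged ring is argued, not proven. The fallback sets out from 14 and changes the ring closure to a copper-free, amine-free Stille coupling. Bu3SnOMe with cat. ZnBr2 in THF converts the terminal alkyne into methyl (2E,5R)-2-bromo-8-{(2RS,5R)-5-methyl-3-oxo-5-[3-(tributylstannyl)prop-2-yn-1-yl]oxolan-2-yl}-7-oxo-5-(prop-1-en-2-yl)oct-2-enoate F5. Pd2(dba)3/AsPh3 in THF at 50 °C under high dilution closes the ring to 15, and the same DBU treatment gives 16, where the fallback comes back to the route.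

## Further compounds

F1 | step 5 | trimethyl{[(5R)-5-methyl-5-(prop-2-yn-1-yl)-4,5-dihydrofuran-3-yl]oxy}silane | C#CC[C@]1(C)CC(O[Si](C)(C)C)=CO1
F2 | step 5 | (2RS,5R)-2-[(dimethylamino)methyl]-5-methyl-5-(prop-2-yn-1-yl)oxolan-3-one | C#CC[C@]1(C)CC(=O)C(CN(C)C)O1
F3 | step 5 | N,N,N-trimethyl-1-[(2RS,5R)-5-methyl-3-oxo-5-(prop-2-yn-1-yl)oxolan-2-yl]methanaminium iodide | C#CC[C@]1(C)CC(=O)C(C[N+](C)(C)C)O1.[I-]
F4 | step 8 | Se-phenyl (3R)-5-oxo-3-(prop-1-en-2-yl)pentaneselenoate | O=CC[C@H](CC(=O)[Se]c1ccccc1)C(C)=C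
F5 | step 10 | methyl (2E,5R)-2-bromo-8-{(2RS,5R)-5-methyl-3-oxo-5-[3-(tributylstannyl)prop-2-yn-1-yl]oxolan-2-yl}-7-oxo-5-(prop-1-en-2-yl)oct-2-enoate | C=C(C)[C@H](C/C=C(\C(=O)OC)Br)CC(=O)CC1O[C@](C)(CC#C[Sn](CCCC)(CCCC)CCCC)CC1=O
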